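**Strategy.** The ester is cleaved into a C1–C10 acid and a C11–C34 alcohol, and the acid rests on disconnection of C4–C5 in oxolane ring A (C3–C6). The key step is a 5-exo-trig radical cyclisation: a primary radical at C5 of a β-(allyloxy)alkyl selenide adds to the inner carbon of the C3 vinyl group, closing ring A, turning the alkene terminus into the C4 methyl group and relaying the C3 stereocentre to C4. It exploits the 3-oxa-5-hexenyl array C5–C6–O–C3–C4=CH2 hidden in ring A. The precursor is an acyclic bis-secondary ether whose C3 and C6 centres come from iridium-catalysed allylic etherification and glycidol.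

Key step: step 5

Remark: atoms are numbered C1 (ester carbonyl) to C10 in the acid part and C11 (isopropenyl carbon) to C34 (butyl terminus) in the alcohol part; ring A is the C3–C6 oxolane, ring B the C20–C23 oxolane; TBS = tert-butyldimethylsilyl, PMB = 4-methoxybenzyl, Tr = trityl; the 4-hydroxy ketone (O15–H, C18=O) is assumed to be isolable in the open form drawn.

Step 1
Reactants: 1 (R)-2-[(trityloxy)methyl]oxirane
Product: 2 (S)-1-(phenylselanyl)-3-(trityloxy)propan-2-ol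
Conditions: (PhSe)2, NaBH4, EtOH, 0 °C to rt
Reagents that add atoms: diphenyl diselenide, c1ccc(cc1)[Se][Se]c1ccccc1
Why: Benzeneselenolate should open the terminal epoxide at CH2 (SN2 epoxide opening), so the C6 stereocentre comes untouched from the glycidol pool and C5 gains its radical precursor.

Step 2
Reactants: 3 but-3-en-1-ol
Product: 4 1-[(but-3-en-1-yloxy)methyl]-4-methoxybenzene
Conditions: NaH, PMBCl, Bu4NI (cat.), THF/DMF, 0 °C to rt
Reagents that add atoms: 4-methoxybenzyl chloride, COc1ccc(CCl)cc1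
Why: Williamson ether synthesis should mask the future C1 oxygen as a PMB ether that survives all steps up to step 11.

Step 3
Reactants: 4 1-[(but-3-en-1-yloxy)methyl]-4-methoxybenzene; 5 allyl methyl carbonate
Product: 6 methyl (E)-5-[(4-methoxybenzyl)oxy]pent-2-en-1-yl carbonate
Conditions: second-generation Grubbs catalyst (H2IMes)(PCy3)Cl2Ru=CHPh (3 mol %), 5 (3 equiv), CH2Cl2, 40 °C
Reagents that add atoms: none
Why: Olefin cross-metathesis of two terminal alkenes should give the linear E-allylic carbonate with loss of ethene.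

Step 4
Reactants: 2 (S)-1-(phenylselanyl)-3-(trityloxy)propan-2-ol; 6 methyl (E)-5-[(4-methoxybenzyl)oxy]pent-2-en-1-yl carbonate
Product: 9 (3S)-5-[(4-methoxybenzyl)oxy]pent-1-en-3-yl (2S)-1-(phenylselanyl)-3-(trityloxy)propan-2-yl ether, via lithium alkoxide 7 (not isolated), via copper alkoxide 8 (not isolated)
Conditions: n-BuLi, THF, 0 °C; CuI; then 6, [Ir(cod)Cl]2 (2 mol %), (Ra,Rc,Rc)-O,O'-(1,1'-binaphthalene-2,2'-diyl) N,N-bis(1-phenylethyl)phosphoramidite (4 mol %), THF, rt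
Reagents that add atoms: none
Why: Iridium-catalysed asymmetric allylic etherification with a copper alkoxide (Hartwig type) should give the branched ether, the new C3 centre being set as S by catalyst control (ligand antipode chosen accordingly) while C6 is not touched.

Step 5
Reactants: 9 (3S)-5-[(4-methoxybenzyl)oxy]pent-1-en-3-yl (2S)-1-(phenylselanyl)-3-(trityloxy)propan-2-yl ether
Product: 10 (2S,3R,5R)-2-{2-[(4-methoxybenzyl)oxy]ethyl}-3-methyl-5-[(trityloxy)methyl]oxolane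
Conditions: Bu3SnH (1.3 equiv, slow addition), Et3B (0.2 equiv), air, toluene (0.01 M), −40 °C to rt
Reagents that add atoms: none
Why: Bu3Sn• should abstract the phenylselanyl group to give the primary C5 radical, which adds to the inner vinyl carbon C4, and the resulting primary radical takes a hydrogen atom from Bu3SnH so that the alkene terminus becomes the C4 methyl group. The closest known reaction type is the 5-exo-trig cyclisation of 3-oxa-5-hexenyl (β-alkoxyalkyl) radicals, as in the Ueno–Stork reaction. Ring A (O–C3–C4–C5–C6) is closed in the 5-exo-trig mode by formation of C4–C5. The new stereocentre C4 is controlled by the allylic C3 centre: in the Beckwith–Houk chair-like transition state the C3 side chain lies pseudo-equatorial, which places the methyl group trans to it and, because the ether is already 3,6-trans, cis to the C6 substituent. The step needs exo over endo closure and cyclisation faster than reduction or hydrogen-atom translocation; the fast oxygen-tethered 5-exo closure, the low stannane concentration and the absence of weak C–H bonds within 1,5-reach of C5 (trityl at O7) should secure this, and the low temperature sharpens the facial bias.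

Step 6
Reactants: 10 (2S,3R,5R)-2-{2-[(4-methoxybenzyl)oxy]ethyl}-3-methyl-5-[(trityloxy)methyl]oxolane
Product: 11 [(2R,4R,5S)-5-{2-[(4-methoxybenzyl)oxy]ethyl}-4-methyloxolan-2-yl]methanol
Conditions: TsOH·H2O (cat.), MeOH/CH2Cl2, 0 °C
Reagents that add atoms: none
Why: Acid-catalysed solvolysis of the trityl ether (SN1) should free O7 while the PMB ether survives.

Step 7
Reactants: 11 [(2R,4R,5S)-5-{2-[(4-methoxybenzyl)oxy]ethyl}-4-methyloxolan-2-yl]methanol
Product: 12 (2R,4R,5S)-5-{2-[(4-methoxybenzyl)oxy]ethyl}-4-methyloxolane-2-carbaldehyde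
Conditions: Dess–Martin periodinane, NaHCO3, CH2Cl2, 0 °C to rt
Reagents that add atoms: none
Why: Buffered Dess–Martin oxidation should give the α-alkoxy aldehyde (C7) without epimerisation at C6.

Step 8
Reactants: 13 (allyloxy)(tert-butyl)dimethylsilane
Product: 15 tributyl{(2Z)-3-[(tert-butyldimethylsilyl)oxy]prop-2-en-1-yl}stannane, via allyllithium 14 (not isolated)
Conditions: s-BuLi, THF/HMPA, −78 °C; then Bu3SnCl
Reagents that add atoms: tributyltin chloride, CCCC[Sn](Cl)(CCCC)CCCC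
Why: Metalation of the allyl silyl ether and stannylation at the carbon terminus should give the Z-γ-silyloxyallylstannane (Keck reagent), the Z geometry arising from the oxygen-chelated allyllithium.

Step 9
Reactants: 12 (2R,4R,5S)-5-{2-[(4-methoxybenzyl)oxy]ethyl}-4-methyloxolane-2-carbaldehyde; 15 tributyl{(2Z)-3-[(tert-butyldimethylsilyl)oxy]prop-2-en-1-yl}stannane
Product: 16 (1S,2S)-2-(TBS-oxy)-1-[(2R,4R,5S)-5-{2-[(4-methoxybenzyl)oxy]ethyl}-4-methyloxolan-2-yl]but-3-en-1-ol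
Conditions: MgBr2·OEt2 (3 equiv), CH2Cl2, −78 to −20 °C; aq. NH4Cl
Reagents that add atoms: none
Why: Chelation-controlled allylstannane addition (Keck, SE2') should set C7 syn to the ring A oxygen through the magnesium chelate of aldehyde and ring oxygen (Cram chelate) and C8 syn to C7 through the open antiperiplanar transition state of the Z-γ-oxygenated stannane, installing the vinyl group C9=C10 at the same time.

Step 10
Reactants: 16 (1S,2S)-2-(TBS-oxy)-1-[(2R,4R,5S)-5-{2-[(4-methoxybenzyl)oxy]ethyl}-4-methyloxolan-2-yl]but-3-en-1-ol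
Product: 17 (2S,3R,5R)-5-[(1S,2S)-1,2-bis(TBS-oxy)but-3-en-1-yl]-2-{2-[(4-methoxybenzyl)oxy]ethyl}-3-methyloxolane
Conditions: TBSOTf, 2,6-lutidine, CH2Cl2, −78 to 0 °C
Reagents that add atoms: tert-butyldimethylsilyl triflate, CC(C)(C)[Si](C)(C)OS(=O)(=O)C(F)(F)F
Why: Silylation of the hindered secondary alcohol with the silyl triflate should give the fluoride-labile bis-silyl ether.

Step 11
Reactants: 17 (2S,3R,5R)-5-[(1S,2S)-1,2-bis(TBS-oxy)but-3-en-1-yl]-2-{2-[(4-methoxybenzyl)oxy]ethyl}-3-methyloxolane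
Product: 18 2-[(2S,3R,5R)-5-[(1S,2S)-1,2-bis(TBS-oxy)but-3-en-1-yl]-3-methyloxolan-2-yl]ethan-1-ol
Conditions: DDQ, CH2Cl2/pH 7 buffer, 0 °C
Reagents that add atoms: none
Why: Oxidative PMB cleavage with DDQ should free the C1 alcohol without touching the silyl ethers or the terminal alkene.

Step 12
Reactants: 18 2-[(2S,3R,5R)-5-[(1S,2S)-1,2-bis(TBS-oxy)but-3-en-1-yl]-3-methyloxolan-2-yl]ethan-1-ol
Product: 20 2-[(2S,3R,5R)-5-[(1S,2S)-1,2-bis(TBS-oxy)but-3-en-1-yl]-3-methyloxolan-2-yl]acetic acid, via aldehyde 19 (not isolated)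
Conditions: TEMPO (cat.), PhI(OAc)2, MeCN/H2O, rt
Reagents that add atoms: water, O
Why: Oxoammonium (TEMPO) oxidation should take the primary alcohol through the aldehyde hydrate to the C1 acid under conditions that spare the alkene and the silyl ethers.

Step 13
Reactants: 21 2-methylidenehexanal; 22 ethynyltrimethylsilane
Product: 24 (3S)-4-methylidene-1-(trimethylsilyl)oct-1-yn-3-ol, via alkynylzinc 23 (not isolated)
Conditions: Me2Zn, (R,R)-ProPhenol (10 mol %), Ph3P=O (20 mol %), toluene, 4 °C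
Reagents that add atoms: none
Why: Zinc/ProPhenol-catalysed asymmetric alkynylation of an α-substituted enal (Trost) should set C29 as S by catalyst control (ligand antipode chosen accordingly).

Step 14
Reactants: 24 (3S)-4-methylidene-1-(trimethylsilyl)oct-1-yn-3-ol
Product: 25 (3S)-4-methylideneoct-1-yn-3-ol
Conditions: K2CO3, MeOH, rt
Reagents that add atoms: none
Why: Base-mediated methanolysis of the alkynyl–silicon bond should give the terminal alkyne.

Step 15
Reactants: 25 (3S)-4-methylideneoct-1-yn-3-ol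
Product: 26 tert-butyldimethyl{[(3S)-4-methylideneoct-1-yn-3-yl]oxy}silane
Conditions: TBSCl, imidazole, DMF, rt
Reagents that add atoms: tert-butyldimethylsilyl chloride, CC(C)(C)[Si](C)(C)Cl
Why: Standard silylation should protect O29.

Step 16
Reactants: 26 tert-butyldimethyl{[(3S)-4-methylideneoct-1-yn-3-yl]oxy}silane
Product: 28 tert-butyl{[(1E,3S)-1-iodo-2-methyl-4-methylideneoct-1-en-3-yl]oxy}dimethylsilane, via vinylalane 27 (not isolated)
Conditions: Me3Al, Cp2ZrCl2 (0.3 equiv), CH2Cl2, 0 °C to rt; then I2, THF, −30 °C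
Reagents that add atoms: trimethylaluminium, C[Al](C)C; iodine, II
Why: Negishi zirconium-catalysed methylalumination should add methyl and aluminium syn across the alkyne (methyl to C28) and iodinolysis with retention should give the E trisubstituted vinyl iodide, the less reactive 1,1-disubstituted alkene being spared.

Step 17
Reactants: 28 tert-butyl{[(1E,3S)-1-iodo-2-methyl-4-methylideneoct-1-en-3-yl]oxy}dimethylsilane; 29 (E)-1,2-bis(tributylstannyl)ethene
Product: 30 tributyl{(1E,3E,5S)-5-(TBS-oxy)-4-methyl-6-methylidenedeca-1,3-dien-1-yl}stannane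
Conditions: PdCl2(MeCN)2 (5 mol %), 29 (3 equiv), DMF, rt
Reagents that add atoms: none
Why: Stille coupling with an excess of the distannane should stop after one coupling and give the E,E-dienylstannane with retention of both alkene geometries.

Step 18
Reactants: 31 1,3-dithiane; 32 2-(2-bromoethyl)-1,3-dioxolane
Product: 34 2-[2-(1,3-dioxolan-2-yl)ethyl]-1,3-dithiane, via 2-lithio-1,3-dithiane 33 (not isolated)
Conditions: n-BuLi, THF, −30 °C; then 32, −78 °C to rt
Reagents that add atoms: none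
Why: Corey–Seebach alkylation of the lithiated dithiane with the primary bromide should install the masked C18 carbonyl.

Step 19
Reactants: 34 2-[2-(1,3-dioxolan-2-yl)ethyl]-1,3-dithiane
Product: 35 3-(1,3-dithian-2-yl)propanal
Conditions: 1 M HCl, THF, rt
Reagents that add atoms: water, O
Why: Aqueous acid should hydrolyse the O,O-acetal selectively because the S,S-acetal is stable to Brønsted acid.

Step 20
Reactants: 36 (4S)-4-benzyl-3-propanoyl-1,3-oxazolidin-2-one; 37 propanoyl chloride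
Product: 39 (4S)-4-benzyl-3-[(2R)-2-methyl-3-oxopentanoyl]-1,3-oxazolidin-2-one, via lithium enolate 38 (not isolated)
Conditions: LiN(iPr)2, THF, −78 °C; then 37
Reagents that add atoms: none
Why: Evans acylation of the chelated Z-enolate from the face opposite to the benzyl group should set C12 as 2R, and allylic strain keeps this centre from epimerising in the β-keto imide.

Step 21
Reactants: 39 (4S)-4-benzyl-3-[(2R)-2-methyl-3-oxopentanoyl]-1,3-oxazolidin-2-one; 35 3-(1,3-dithian-2-yl)propanal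
Product: 41 (4S)-4-benzyl-3-[(2R,4S,5S)-7-(1,3-dithian-2-yl)-5-hydroxy-2,4-dimethyl-3-oxoheptanoyl]-1,3-oxazolidin-2-one, via boron enolate 40 (not isolated)
Conditions: (c-C6H11)2BCl, EtNMe2, Et2O, 0 °C; then 35, −78 °C; MeOH/pH 7 buffer work-up
Reagents that add atoms: none
Why: The Evans β-keto imide boron aldol through the E-enolate and a chair transition state should give the anti,anti adduct, the C12 centre directing the enolate face so that the C14 methyl is anti to the C12 methyl and O15 is anti to the C14 methyl.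

Step 22
Reactants: 41 (4S)-4-benzyl-3-[(2R,4S,5S)-7-(1,3-dithian-2-yl)-5-hydroxy-2,4-dimethyl-3-oxoheptanoyl]-1,3-oxazolidin-2-one
Product: 42 (4S)-4-benzyl-3-[(2R,3S,4S,5S)-7-(1,3-dithian-2-yl)-3,5-dihydroxy-2,4-dimethylheptanoyl]-1,3-oxazolidin-2-one
Conditions: Zn(BH4)2, CH2Cl2/Et2O, −78 to −20 °C
Reagents that add atoms: none
Why: Chelation-controlled reduction of the β-hydroxy ketone with zinc borohydride should deliver hydride to the zinc chelate and set O13 syn to O15 (1,3-syn diol).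

Step 23
Reactants: 42 (4S)-4-benzyl-3-[(2R,3S,4S,5S)-7-(1,3-dithian-2-yl)-3,5-dihydroxy-2,4-dimethylheptanoyl]-1,3-oxazolidin-2-one
Product: 43 (2R,3S,4S,5S)-7-(1,3-dithian-2-yl)-3,5-dihydroxy-N-methoxy-N,2,4-trimethylheptanamide
Conditions: Me3Al, MeNHOMe·HCl, CH2Cl2, −20 to 0 °C
Reagents that add atoms: N,O-dimethylhydroxylamine hydrochloride, CNOC.Cl
Why: Aluminium-amide transamidation, assisted by the free β-hydroxyl group, should replace the auxiliary by the Weinreb amide without epimerisation.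

Step 24
Reactants: 43 (2R,3S,4S,5S)-7-(1,3-dithian-2-yl)-3,5-dihydroxy-N-methoxy-N,2,4-trimethylheptanamide
Product: 44 (2R,3S,4S,5S)-3,5-bis(TBS-oxy)-7-(1,3-dithian-2-yl)-N-methoxy-N,2,4-trimethylheptanamide
Conditions: TBSOTf, 2,6-lutidine, CH2Cl2, −78 to 0 °C
Reagents that add atoms: tert-butyldimethylsilyl triflate, CC(C)(C)[Si](C)(C)OS(=O)(=O)C(F)(F)F
Why: Silylation of both secondary alcohols with the silyl triflate should give the bis-silyl ether.

Step 25
Reactants: 44 (2R,3S,4S,5S)-3,5-bis(TBS-oxy)-7-(1,3-dithian-2-yl)-N-methoxy-N,2,4-trimethylheptanamide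
Product: 45 (3R,4S,5S,6S)-4,6-bis(TBS-oxy)-8-(1,3-dithian-2-yl)-3,5-dimethyloctan-2-one
Conditions: MeMgBr, THF, 0 °C
Reagents that add atoms: methylmagnesium bromide, C[Mg]Br
Why: Weinreb ketone synthesis should stop at the methyl ketone (C11) through the stable magnesium chelate.

Step 26
Reactants: 45 (3R,4S,5S,6S)-4,6-bis(TBS-oxy)-8-(1,3-dithian-2-yl)-3,5-dimethyloctan-2-one
Product: 46 2-[(3S,4S,5R,6S)-3,5-bis(TBS-oxy)-4,6,7-trimethyloct-7-en-1-yl]-1,3-dithiane
Conditions: Ph3PCH3Br, KN(SiMe3)2, THF, 0 °C to rt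
Reagents that add atoms: methyltriphenylphosphonium bromide, C[P+](c1ccccc1)(c1ccccc1)c1ccccc1.[Br-]
Why: Wittig methylenation with the salt-free non-stabilised ylide at low temperature should give the isopropenyl group without epimerisation at C12.

Step 27
Reactants: 47 (S)-2-[(trityloxy)methyl]oxirane
Product: 48 (2S)-1-(trityloxy)hex-5-en-2-ol
Conditions: allylmagnesium bromide, CuI (10 mol %), THF, −40 to 0 °C
Reagents that add atoms: allylmagnesium bromide, C=CC[Mg]Br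
Why: Copper-catalysed Grignard opening of the terminal epoxide at CH2 should give the homoallyl-extended alcohol with C23 taken unchanged from the glycidol pool.

Step 28
Reactants: 48 (2S)-1-(trityloxy)hex-5-en-2-ol
Product: 49 {[(2S)-2-[(2,6-dichlorobenzyl)oxy]hex-5-en-1-yl]oxy}triphenylmethane
Conditions: NaH, 2,6-dichlorobenzyl bromide, Bu4NI (cat.), THF/DMF, 0 °C to rt
Reagents that add atoms: 2,6-dichlorobenzyl bromide, Clc1cccc(Cl)c1CBr
Why: Williamson etherification should install the bulky benzyl ether needed for cis-selective cyclisation, the trityl group being unable to migrate under base.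

Step 29
Reactants: 49 {[(2S)-2-[(2,6-dichlorobenzyl)oxy]hex-5-en-1-yl]oxy}triphenylmethane
Product: 50 (2R,5S)-2-(iodomethyl)-5-[(trityloxy)methyl]oxolane
Conditions: I2, MeCN, 0 °C
Reagents that add atoms: iodine, II
Why: 5-exo-trig iodoetherification through the O-benzyl oxonium ion (Rychnovsky–Bartlett) should give the 2,5-cis ring B, because the bulky benzyl group sits trans to both ring substituents before it is lost, so C20 is set by C23.

Step 30
Reactants: 46 2-[(3S,4S,5R,6S)-3,5-bis(TBS-oxy)-4,6,7-trimethyloct-7-en-1-yl]-1,3-dithiane; 50 (2R,5S)-2-(iodomethyl)-5-[(trityloxy)methyl]oxolane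
Product: 52 2-[(3S,4S,5R,6S)-3,5-bis(TBS-oxy)-4,6,7-trimethyloct-7-en-1-yl]-2-{[(2R,5S)-5-(trityloxymethyl)oxolan-2-yl]methyl}-1,3-dithiane, via lithiodithiane 51 (not isolated)
Conditions: t-BuLi, THF/HMPA (10:1), −78 °C; then 50, −78 to −40 °C
Reagents that add atoms: none
Why: Corey–Seebach alkylation of the 2-lithio-1,3-dithiane (acyl-anion equivalent at C18) with the primary iodide should forge C18–C19 and keep the ketone masked.

Step 31
Reactants: 52 2-[(3S,4S,5R,6S)-3,5-bis(TBS-oxy)-4,6,7-trimethyloct-7-en-1-yl]-2-{[(2R,5S)-5-(trityloxymethyl)oxolan-2-yl]methyl}-1,3-dithiane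
Product: 53 [(2S,5R)-5-({2-[(3S,4S,5R,6S)-3,5-bis(TBS-oxy)-4,6,7-trimethyloct-7-en-1-yl]-1,3-dithian-2-yl}methyl)oxolan-2-yl]methanol
Conditions: camphorsulfonic acid (cat.), MeOH/CH2Cl2, 0 °C
Reagents that add atoms: none
Why: Acid-catalysed detritylation (SN1 solvolysis) should free O24 while the hindered secondary silyl ethers and the dithiane survive.

Step 32
Reactants: 53 [(2S,5R)-5-({2-[(3S,4S,5R,6S)-3,5-bis(TBS-oxy)-4,6,7-trimethyloct-7-en-1-yl]-1,3-dithian-2-yl}methyl)oxolan-2-yl]methanol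
Product: 54 (2S,5R)-5-({2-[(3S,4S,5R,6S)-3,5-bis(TBS-oxy)-4,6,7-trimethyloct-7-en-1-yl]-1,3-dithian-2-yl}methyl)oxolane-2-carbaldehyde
Conditions: SO3·pyridine, DMSO, iPr2NEt, CH2Cl2, 0 °C
Reagents that add atoms: none
Why: Parikh–Doering oxidation should give the C24 aldehyde without oxidising the dithiane sulfur or epimerising C23.

Step 33
Reactants: 30 tributyl{(1E,3E,5S)-5-(TBS-oxy)-4-methyl-6-methylidenedeca-1,3-dien-1-yl}stannane; 54 (2S,5R)-5-({2-[(3S,4S,5R,6S)-3,5-bis(TBS-oxy)-4,6,7-trimethyloct-7-en-1-yl]-1,3-dithian-2-yl}methyl)oxolane-2-carbaldehyde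
Product: 57 (1S,2E,4E,6S)-6-(TBS-oxy)-1-[(2S,5R)-5-({2-[(3S,4S,5R,6S)-3,5-bis(TBS-oxy)-4,6,7-trimethyloct-7-en-1-yl]-1,3-dithian-2-yl}methyl)oxolan-2-yl]-5-methyl-7-methylideneundeca-2,4-dien-1-ol, via dienyllithium 55 (not isolated), via dienylmagnesium bromide 56 (not isolated)
Conditions: 30, n-BuLi, THF, −78 °C; MgBr2·OEt2; then 54 precomplexed with MgBr2·OEt2, CH2Cl2, −78 °C
Reagents that add atoms: none
Why: Tin–lithium exchange, transmetalation and chelation-controlled (Cram chelate) addition of the dienylmagnesium reagent to the α-alkoxy aldehyde should set C24 syn to the ring B oxygen and join C24–C25 with retention of the diene geometry.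

Step 34
Reactants: 20 2-[(2S,3R,5R)-5-[(1S,2S)-1,2-bis(TBS-oxy)but-3-en-1-yl]-3-methyloxolan-2-yl]acetic acid; 57 the C11–C34 alcohol of step 33
Product: 59 O24 ester of alcohol 57 with acid 20 carrying the C18 dithiane and five TBS ethers, via mixed anhydride 58 (not isolated)
Conditions: 2,4,6-trichlorobenzoyl chloride, Et3N, THF, rt; then 57, DMAP, toluene, rt
Reagents that add atoms: none
Why: Yamaguchi esterification through the mixed anhydride and the acylpyridinium ion should acylate the only free hydroxyl group (O24) without touching any stereocentre.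

Step 35
Reactants: 59 O24 ester carrying the C18 dithiane and five TBS ethers
Product: 60 pentakis-TBS ether (O7, O8, O13, O15, O29) of the target with the free C18 ketone
Conditions: MeI, CaCO3, MeCN/H2O (9:1), 40 °C
Reagents that add atoms: water, O
Why: Alkylative hydrolysis of the dithiane (S-methylation, then hydrolysis of the sulfonium ion) should unmask the C18 ketone under conditions that spare the alkenes, the ester and the silyl ethers.

Step 36
Reactants: 60 pentakis-TBS ether of the target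
Product: 61 target CNP0158416.1, (1S,2E,4E,6S)-6-hydroxy-1-{(2S,5R)-5-[(5S,6S,7R,8S)-5,7-dihydroxy-6,8,9-trimethyl-2-oxodec-9-en-1-yl]oxolan-2-yl}-5-methyl-7-methylideneundeca-2,4-dien-1-yl 2-{(2S,3R,5R)-5-[(1R,2S)-1,2-dihydroxybut-3-en-1-yl]-3-methyloxolan-2-yl}acetate
Conditions: HF·pyridine, pyridine, THF, 0 °C to rt
Reagents that add atoms: none
Why: Buffered fluoride-mediated global desilylation should free the five hydroxyl groups without acid-induced ionisation of the allylic C29 alcohol or β-elimination next to the ketone and ester.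

**Compound list**

1 | (R)-2-[(trityloxy)methyl]oxirane | c1ccccc1C(c1ccccc1)(c1ccccc1)OC[C@H]1CO1 | starting material
2 | (S)-1-(phenylselanyl)-3-(trityloxy)propan-2-ol | c1ccccc1C(c1ccccc1)(c1ccccc1)OC[C@H](O)C[Se]c1ccccc1 | intermediate
3 | but-3-en-1-ol | C=CCCO | starting material
4 | 1-[(but-3-en-1-yloxy)methyl]-4-methoxybenzene | C=CCCOCc1ccc(OC)cc1 | intermediate
5 | allyl methyl carbonate | C=CCOC(=O)OC | starting material
6 | methyl (E)-5-[(4-methoxybenzyl)oxy]pent-2-en-1-yl carbonate | COC(=O)OC/C=C/CCOCc1ccc(OC)cc1 | intermediate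
7 | lithium (S)-1-(phenylselanyl)-3-(trityloxy)propan-2-olate | [Li]O[C@H](C[Se]c1ccccc1)COC(c1ccccc1)(c1ccccc1)c1ccccc1 | intermediate (not isolated)
8 | copper (S)-1-(phenylselanyl)-3-(trityloxy)propan-2-olate | [Cu]O[C@H](C[Se]c1ccccc1)COC(c1ccccc1)(c1ccccc1)c1ccccc1 | intermediate (not isolated)
9 | (3S)-5-[(4-methoxybenzyl)oxy]pent-1-en-3-yl (2S)-1-(phenylselanyl)-3-(trityloxy)propan-2-yl ether | C=C[C@H](CCOCc1ccc(OC)cc1)O[C@H](C[Se]c1ccccc1)COC(c1ccccc1)(c1ccccc1)c1ccccc1 | intermediate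
10 | (2S,3R,5R)-2-{2-[(4-methoxybenzyl)oxy]ethyl}-3-methyl-5-[(trityloxy)methyl]oxolane | c1ccccc1C(c1ccccc1)(c1ccccc1)OC[C@H]1C[C@@H](C)[C@H](CCOCc2ccc(OC)cc2)O1 | intermediate
11 | [(2R,4R,5S)-5-{2-[(4-methoxybenzyl)oxy]ethyl}-4-methyloxolan-2-yl]methanol | OC[C@H]1C[C@@H](C)[C@H](CCOCc2ccc(OC)cc2)O1 | intermediate
12 | (2R,4R,5S)-5-{2-[(4-methoxybenzyl)oxy]ethyl}-4-methyloxolane-2-carbaldehyde | O=C[C@H]1C[C@@H](C)[C@H](CCOCc2ccc(OC)cc2)O1 | intermediate
13 | (allyloxy)(tert-butyl)dimethylsilane | C=CCO[Si](C)(C)C(C)(C)C | starting material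
14 | (Z)-3-[(tert-butyldimethylsilyl)oxy]allyllithium | [Li]C/C=C\O[Si](C)(C)C(C)(C)C | intermediate (not isolated)
15 | tributyl{(2Z)-3-[(tert-butyldimethylsilyl)oxy]prop-2-en-1-yl}stannane | CCCC[Sn](CCCC)(CCCC)C/C=C\O[Si](C)(C)C(C)(C)C | intermediate
16 | (1S,2S)-2-(TBS-oxy)-1-[(2R,4R,5S)-5-{2-[(4-methoxybenzyl)oxy]ethyl}-4-methyloxolan-2-yl]but-3-en-1-ol | C=C[C@H](O[Si](C)(C)C(C)(C)C)[C@@H](O)[C@H]1C[C@@H](C)[C@H](CCOCc2ccc(OC)cc2)O1 | intermediate
17 | (2S,3R,5R)-5-[(1S,2S)-1,2-bis(TBS-oxy)but-3-en-1-yl]-2-{2-[(4-methoxybenzyl)oxy]ethyl}-3-methyloxolane | C=C[C@H](O[Si](C)(C)C(C)(C)C)[C@@H](O[Si](C)(C)C(C)(C)C)[C@H]1C[C@@H](C)[C@H](CCOCc2ccc(OC)cc2)O1 | intermediate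
18 | 2-[(2S,3R,5R)-5-[(1S,2S)-1,2-bis(TBS-oxy)but-3-en-1-yl]-3-methyloxolan-2-yl]ethan-1-ol | C=C[C@H](O[Si](C)(C)C(C)(C)C)[C@@H](O[Si](C)(C)C(C)(C)C)[C@H]1C[C@@H](C)[C@H](CCO)O1 | intermediate
19 | 2-[(2S,3R,5R)-5-[(1S,2S)-1,2-bis(TBS-oxy)but-3-en-1-yl]-3-methyloxolan-2-yl]acetaldehyde | C=C[C@H](O[Si](C)(C)C(C)(C)C)[C@@H](O[Si](C)(C)C(C)(C)C)[C@H]1C[C@@H](C)[C@H](CC=O)O1 | intermediate (not isolated)
20 | 2-[(2S,3R,5R)-5-[(1S,2S)-1,2-bis(TBS-oxy)but-3-en-1-yl]-3-methyloxolan-2-yl]acetic acid (C1–C10 acid) | C=C[C@H](O[Si](C)(C)C(C)(C)C)[C@@H](O[Si](C)(C)C(C)(C)C)[C@H]1C[C@@H](C)[C@H](CC(=O)O)O1 | intermediate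
21 | 2-methylidenehexanal | CCCCC(=C)C=O | starting material
22 | ethynyltrimethylsilane | C#C[Si](C)(C)C | starting material
23 | methyl[(trimethylsilyl)ethynyl]zinc | C[Zn]C#C[Si](C)(C)C | intermediate (not isolated)
24 | (3S)-4-methylidene-1-(trimethylsilyl)oct-1-yn-3-ol | C[Si](C)(C)C#C[C@@H](O)C(=C)CCCC | intermediate
25 | (3S)-4-methylideneoct-1-yn-3-ol | C#C[C@@H](O)C(=C)CCCC | intermediate
26 | tert-butyldimethyl{[(3S)-4-methylideneoct-1-yn-3-yl]oxy}silane | C#C[C@@H](O[Si](C)(C)C(C)(C)C)C(=C)CCCC | intermediate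
27 | dimethyl{(1E,3S)-3-(TBS-oxy)-2-methyl-4-methylideneoct-1-en-1-yl}alane | C[Al](C)/C=C(\C)[C@@H](O[Si](C)(C)C(C)(C)C)C(=C)CCCC | intermediate (not isolated)
28 | tert-butyl{[(1E,3S)-1-iodo-2-methyl-4-methylideneoct-1-en-3-yl]oxy}dimethylsilane | I/C=C(\C)[C@@H](O[Si](C)(C)C(C)(C)C)C(=C)CCCC | intermediate
29 | (E)-1,2-bis(tributylstannyl)ethene | CCCC[Sn](CCCC)(CCCC)/C=C/[Sn](CCCC)(CCCC)CCCC | starting material
30 | tributyl{(1E,3E,5S)-5-(TBS-oxy)-4-methyl-6-methylidenedeca-1,3-dien-1-yl}stannane | CCCC[Sn](CCCC)(CCCC)/C=C/C=C(\C)[C@@H](O[Si](C)(C)C(C)(C)C)C(=C)CCCC | intermediate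
31 | 1,3-dithiane | C1CSCSC1 | starting material
32 | 2-(2-bromoethyl)-1,3-dioxolane | BrCCC1OCCO1 | starting material
33 | 2-lithio-1,3-dithiane | [Li]C1SCCCS1 | intermediate (not isolated)
34 | 2-[2-(1,3-dioxolan-2-yl)ethyl]-1,3-dithiane | C1COC(CCC2SCCCS2)O1 | intermediate
35 | 3-(1,3-dithian-2-yl)propanal | O=CCCC1SCCCS1 | intermediate
36 | (4S)-4-benzyl-3-propanoyl-1,3-oxazolidin-2-one | CCC(=O)N1[C@@H](Cc2ccccc2)COC1=O | starting material
37 | propanoyl chloride | CCC(=O)Cl | starting material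
38 | lithium (Z)-enolate of 36 | C/C=C(\O[Li])N1[C@@H](Cc2ccccc2)COC1=O | intermediate (not isolated)
39 | (4S)-4-benzyl-3-[(2R)-2-methyl-3-oxopentanoyl]-1,3-oxazolidin-2-one | CCC(=O)[C@@H](C)C(=O)N1[C@@H](Cc2ccccc2)COC1=O | intermediate
40 | dicyclohexylboron (E)-enolate of 39 | C/C=C(/OB(C1CCCCC1)C1CCCCC1)[C@@H](C)C(=O)N1[C@@H](Cc2ccccc2)COC1=O | intermediate (not isolated)
41 | (4S)-4-benzyl-3-[(2R,4S,5S)-7-(1,3-dithian-2-yl)-5-hydroxy-2,4-dimethyl-3-oxoheptanoyl]-1,3-oxazolidin-2-one | C1(SCCCS1)CC[C@H](O)[C@H](C)C(=O)[C@@H](C)C(=O)N1[C@@H](Cc2ccccc2)COC1=O | intermediate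
42 | (4S)-4-benzyl-3-[(2R,3S,4S,5S)-7-(1,3-dithian-2-yl)-3,5-dihydroxy-2,4-dimethylheptanoyl]-1,3-oxazolidin-2-one | C1(SCCCS1)CC[C@H](O)[C@H](C)[C@H](O)[C@@H](C)C(=O)N1[C@@H](Cc2ccccc2)COC1=O | intermediate
43 | (2R,3S,4S,5S)-7-(1,3-dithian-2-yl)-3,5-dihydroxy-N-methoxy-N,2,4-trimethylheptanamide | C1(SCCCS1)CC[C@H](O)[C@H](C)[C@H](O)[C@@H](C)C(=O)N(C)OC | intermediate
44 | (2R,3S,4S,5S)-3,5-bis(TBS-oxy)-7-(1,3-dithian-2-yl)-N-methoxy-N,2,4-trimethylheptanamide | C1(SCCCS1)CC[C@H](O[Si](C)(C)C(C)(C)C)[C@H](C)[C@H](O[Si](C)(C)C(C)(C)C)[C@@H](C)C(=O)N(C)OC | intermediate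
45 | (3R,4S,5S,6S)-4,6-bis(TBS-oxy)-8-(1,3-dithian-2-yl)-3,5-dimethyloctan-2-one | C1(SCCCS1)CC[C@H](O[Si](C)(C)C(C)(C)C)[C@H](C)[C@H](O[Si](C)(C)C(C)(C)C)[C@@H](C)C(C)=O | intermediate
46 | 2-[(3S,4S,5R,6S)-3,5-bis(TBS-oxy)-4,6,7-trimethyloct-7-en-1-yl]-1,3-dithiane (C11–C18) | C1(SCCCS1)CC[C@H](O[Si](C)(C)C(C)(C)C)[C@H](C)[C@H](O[Si](C)(C)C(C)(C)C)[C@@H](C)C(C)=C | intermediate
47 | (S)-2-[(trityloxy)methyl]oxirane | c1ccccc1C(c1ccccc1)(c1ccccc1)OC[C@@H]1CO1 | starting material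
48 | (2S)-1-(trityloxy)hex-5-en-2-ol | c1ccccc1C(c1ccccc1)(c1ccccc1)OC[C@@H](O)CCC=C | intermediate
49 | {[(2S)-2-[(2,6-dichlorobenzyl)oxy]hex-5-en-1-yl]oxy}triphenylmethane | c1ccccc1C(c1ccccc1)(c1ccccc1)OC[C@@H](OCc1c(Cl)cccc1Cl)CCC=C | intermediate
50 | (2R,5S)-2-(iodomethyl)-5-[(trityloxy)methyl]oxolane (ring B, cis) | c1ccccc1C(c1ccccc1)(c1ccccc1)OC[C@@H]1CC[C@H](CI)O1 | intermediate
51 | 2-lithio derivative of 46 | [Li]C1(SCCCS1)CC[C@H](O[Si](C)(C)C(C)(C)C)[C@H](C)[C@H](O[Si](C)(C)C(C)(C)C)[C@@H](C)C(C)=C | intermediate (not isolated)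
52 | 2-[(3S,4S,5R,6S)-3,5-bis(TBS-oxy)-4,6,7-trimethyloct-7-en-1-yl]-2-{[(2R,5S)-5-(trityloxymethyl)oxolan-2-yl]methyl}-1,3-dithiane | c1ccccc1C(c1ccccc1)(c1ccccc1)OC[C@@H]1CC[C@H](CC2(SCCCS2)CC[C@H](O[Si](C)(C)C(C)(C)C)[C@H](C)[C@H](O[Si](C)(C)C(C)(C)C)[C@@H](C)C(C)=C)O1 | intermediate
53 | [(2S,5R)-5-({2-[(3S,4S,5R,6S)-3,5-bis(TBS-oxy)-4,6,7-trimethyloct-7-en-1-yl]-1,3-dithian-2-yl}methyl)oxolan-2-yl]methanol | OC[C@@H]1CC[C@H](CC2(SCCCS2)CC[C@H](O[Si](C)(C)C(C)(C)C)[C@H](C)[C@H](O[Si](C)(C)C(C)(C)C)[C@@H](C)C(C)=C)O1 | intermediate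
54 | (2S,5R)-5-({2-[(3S,4S,5R,6S)-3,5-bis(TBS-oxy)-4,6,7-trimethyloct-7-en-1-yl]-1,3-dithian-2-yl}methyl)oxolane-2-carbaldehyde | O=C[C@@H]1CC[C@H](CC2(SCCCS2)CC[C@H](O[Si](C)(C)C(C)(C)C)[C@H](C)[C@H](O[Si](C)(C)C(C)(C)C)[C@@H](C)C(C)=C)O1 | intermediate
55 | {(1E,3E,5S)-5-(TBS-oxy)-4-methyl-6-methylidenedeca-1,3-dien-1-yl}lithium | [Li]/C=C/C=C(\C)[C@@H](O[Si](C)(C)C(C)(C)C)C(=C)CCCC | intermediate (not isolated)
56 | {(1E,3E,5S)-5-(TBS-oxy)-4-methyl-6-methylidenedeca-1,3-dien-1-yl}magnesium bromide | Br[Mg]/C=C/C=C(\C)[C@@H](O[Si](C)(C)C(C)(C)C)C(=C)CCCC | intermediate (not isolated)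
57 | (1S,2E,4E,6S)-6-(TBS-oxy)-1-[(2S,5R)-5-({2-[(3S,4S,5R,6S)-3,5-bis(TBS-oxy)-4,6,7-trimethyloct-7-en-1-yl]-1,3-dithian-2-yl}methyl)oxolan-2-yl]-5-methyl-7-methylideneundeca-2,4-dien-1-ol (C11–C34 alcohol) | O[C@@H](/C=C/C=C(\C)[C@@H](O[Si](C)(C)C(C)(C)C)C(=C)CCCC)[C@@H]1CC[C@H](CC2(SCCCS2)CC[C@H](O[Si](C)(C)C(C)(C)C)[C@H](C)[C@H](O[Si](C)(C)C(C)(C)C)[C@@H](C)C(=C)C)O1 | intermediate
58 | mixed anhydride of acid 20 and 2,4,6-trichlorobenzoic acid | C=C[C@H](O[Si](C)(C)C(C)(C)C)[C@@H](O[Si](C)(C)C(C)(C)C)[C@H]1C[C@@H](C)[C@H](CC(=O)OC(=O)c2c(Cl)cc(Cl)cc2Cl)O1 | intermediate (not isolated)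
59 | O24 ester of 57 with 20; C18 as 1,3-dithiane; TBS ethers at O7, O8, O13, O15, O29; (3S,4R,6R,7S,8S,12S,13R,14S,15S,20R,23S,24S,29S,25E,27E) | C=C[C@H](O[Si](C)(C)C(C)(C)C)[C@@H](O[Si](C)(C)C(C)(C)C)[C@H]1C[C@@H](C)[C@H](CC(=O)O[C@@H](/C=C/C=C(\C)[C@@H](O[Si](C)(C)C(C)(C)C)C(=C)CCCC)[C@@H]2CC[C@H](CC3(SCCCS3)CC[C@H](O[Si](C)(C)C(C)(C)C)[C@H](C)[C@H](O[Si](C)(C)C(C)(C)C)[C@@H](C)C(=C)C)O2)O1 | intermediate
60 | pentakis-TBS ether (O7, O8, O13, O15, O29) of the target; free C18 ketone; same descriptors as 59 | C=C[C@H](O[Si](C)(C)C(C)(C)C)[C@@H](O[Si](C)(C)C(C)(C)C)[C@H]1C[C@@H](C)[C@H](CC(=O)O[C@@H](/C=C/C=C(\C)[C@@H](O[Si](C)(C)C(C)(C)C)C(=C)CCCC)[C@@H]2CC[C@H](CC(=O)CC[C@H](O[Si](C)(C)C(C)(C)C)[C@H](C)[C@H](O[Si](C)(C)C(C)(C)C)[C@@H](C)C(=C)C)O2)O1 | intermediate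
61 | CNP0158416.1; (3S,4R,6R,7R,8S,12S,13R,14S,15S,20R,23S,24S,29S,25E,27E) | C=C[C@H](O)[C@@H](O)[C@H]1C[C@@H](C)[C@H](CC(=O)O[C@@H](/C=C/C=C(\C)[C@@H](O)C(=C)CCCC)[C@@H]2CC[C@H](CC(=O)CC[C@H](O)[C@H](C)[C@H](O)[C@@H](C)C(=C)C)O2)O1 | target

**Totals.** Total step count: 36. Longest linear sequence: 15 steps (steps 18, 19, 21–26 and 30–36).

**Steps most likely to fail**

Step 5 (key cyclisation). What may go wrong is poor facial selectivity at C4, because the favoured chair transition state must carry the C6 substituent pseudo-axially, or reduction of the C5 radical before it closes. The fallback closes the same C4–C5 bond through an acetal tether in which C6 is still at the lactol oxidation level (Ueno–Stork cyclisation) and sets C6 afterwards. It sets out from carbonate 6 and comes back to the route at alcohol 11. Iridium-catalysed allylic substitution of 6 with potassium triethylsilanolate, followed by fluoride, should give (3S)-5-[(4-methoxybenzyl)oxy]pent-1-en-3-ol F1. N-Bromosuccinimide and ethyl vinyl ether convert it into the bromoacetal 1-({[(3S)-3-(2-bromo-1-ethoxyethoxy)pent-4-en-1-yl]oxy}methyl)-4-methoxybenzene F2. Bu3SnH/AIBN closes ring A (5-exo-trig, methyl trans to the C3 chain by the same allylic control) to (4R,5S)-2-ethoxy-5-{2-[(4-methoxybenzyl)oxy]ethyl}-4-methyloxolane F3. Oxidation of the cyclic acetal (m-CPBA, BF3·OEt2) gives the lactone (4R,5S)-5-{2-[(4-methoxybenzyl)oxy]ethyl}-4-methyloxolan-2-one F4. Methylenation with Cp2TiMe2 gives the enol ether (2S,3R)-2-{2-[(4-methoxybenzyl)oxy]ethyl}-3-methyl-5-methylideneoxolane F5. Hydroboration (9-borabicyclononane, then H2O2/NaOH) from the face opposite to the C4 methyl group should set C6 and deliver 11.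

Step 4 (allylic etherification). What may go wrong is inhibition of the iridium catalyst by the selenoether, or slow attack of the hindered alkoxide with loss of branched selectivity. The fallback makes the carbon–selenium bond after the ether bond and uses a zinc alkoxide of a halohydrin as the nucleophile. It sets out from epoxide 1 and comes back at selenide 9. LiCl/AcOH opens 1 to (2S)-1-chloro-3-(trityloxy)propan-2-ol F6. Its zinc alkoxide (Et2Zn) is etherified with 6 under the same iridium–phosphoramidite catalysis to (3S)-5-[(4-methoxybenzyl)oxy]pent-1-en-3-yl (2S)-1-chloro-3-(trityloxy)propan-2-yl ether F7. Sodium benzeneselenolate then displaces the primary chloride (SN2) to give 9.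

Step 33 (dienyl addition). What may go wrong is incomplete chelate control, giving poor facial selectivity at C24, or loss of the dienyl metal by protonation. The fallback corrects C24 by an oxidation–reduction sequence under reagent control. It sets out from 57 (as the C24 epimer mixture) and comes back at 57. Dess–Martin oxidation gives the dienone (2E,4E,6S)-6-(TBS-oxy)-1-[(2S,5R)-5-({2-[(3S,4S,5R,6S)-3,5-bis(TBS-oxy)-4,6,7-trimethyloct-7-en-1-yl]-1,3-dithian-2-yl}methyl)oxolan-2-yl]-5-methyl-7-methylideneundeca-2,4-dien-1-one F8. Corey–Bakshi–Shibata reduction (the oxazaborolidine antipode that delivers the 24S alcohol, catecholborane, −78 °C) should return 57.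

**Further compounds**

F1 | step 5 | (3S)-5-[(4-methoxybenzyl)oxy]pent-1-en-3-ol | C=C[C@@H](O)CCOCc1ccc(OC)cc1
F2 | step 5 | 1-({[(3S)-3-(2-bromo-1-ethoxyethoxy)pent-4-en-1-yl]oxy}methyl)-4-methoxybenzene (acetal epimers) | BrCC(OCC)O[C@H](C=C)CCOCc1ccc(OC)cc1
F3 | step 5 | (4R,5S)-2-ethoxy-5-{2-[(4-methoxybenzyl)oxy]ethyl}-4-methyloxolane (acetal epimers) | CCOC1C[C@@H](C)[C@H](CCOCc2ccc(OC)cc2)O1
F4 | step 5 | (4R,5S)-5-{2-[(4-methoxybenzyl)oxy]ethyl}-4-methyloxolan-2-one | O=C1C[C@@H](C)[C@H](CCOCc2ccc(OC)cc2)O1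
F5 | step 5 | (2S,3R)-2-{2-[(4-methoxybenzyl)oxy]ethyl}-3-methyl-5-methylideneoxolane | C=C1C[C@@H](C)[C@H](CCOCc2ccc(OC)cc2)O1
F6 | step 4 | (2S)-1-chloro-3-(trityloxy)propan-2-ol | c1ccccc1C(c1ccccc1)(c1ccccc1)OC[C@H](O)CCl
F7 | step 4 | (3S)-5-[(4-methoxybenzyl)oxy]pent-1-en-3-yl (2S)-1-chloro-3-(trityloxy)propan-2-yl ether | C=C[C@H](CCOCc1ccc(OC)cc1)O[C@H](CCl)COC(c1ccccc1)(c1ccccc1)c1ccccc1
F8 | step 33 | (2E,4E,6S)-6-(TBS-oxy)-1-[(2S,5R)-5-({2-[(3S,4S,5R,6S)-3,5-bis(TBS-oxy)-4,6,7-trimethyloct-7-en-1-yl]-1,3-dithian-2-yl}methyl)oxolan-2-yl]-5-methyl-7-methylideneundeca-2,4-dien-1-one | O=C(/C=C/C=C(\C)[C@@H](O[Si](C)(C)C(C)(C)C)C(=C)CCCC)[C@@H]1CC[C@H](CC2(SCCCS2)CC[C@H](O[Si](C)(C)C(C)(C)C)[C@H](C)[C@H](O[Si](C)(C)C(C)(C)C)[C@@H](C)C(=C)C)O1
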